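The C2–C3 bond of the chroman is the disconnection; it separates ring B with C2 from ring A with C4 and C3, two halves of comparable size. C2 is benzylic to ring B and para to its 4'-oxygen, so it usually reacts as an electrophile. Here its polarity is inverted in a chiral benzylic sulfonium ylide, which adds to an arylacetaldehyde (C3) and closes to a trans (2S,3S)-oxirane; one operation makes C2–C3 and both stereocentres. The precursors are 3,4-bis(benzyloxy)benzyl (2R,5R)-2,5-dimethylthiolanium tetrafluoroborate and 2,4,6-tris(silyloxy)phenylacetaldehyde. A ring A phenol later opens the oxirane at C2 with inversion, closing O1–C2 of ring C as the 2,3-trans (2R,3S) flavan-3-ol.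

Key step: step 8

Remarks on the chemistry:
- Assumption: the (2R,5R)-thiolane is taken to show with the aliphatic aldehyde 10 the facial sense established for aromatic aldehydes, which leads to the (S,S)-oxirane.
- Assumption: 3,4-bis(benzyloxy)benzyl alcohol and 3,4,5-tris(benzyloxy)benzoic acid are taken as catalogue compounds.
- Stereochemical bookkeeping, re-derived and found consistent: (2S,5S)-diol, two inversions, (2R,5R)-thiolane; (2S,3S)-oxirane, inversion at C2 only, (2R,3S)-chroman as in the target.
- Design change: the sulfonium salt is used as its tetrafluoroborate, because bromide dealkylates an electron-rich benzylsulfonium ion reversibly.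
- Design change: the silyl ethers are cleaved with buffered fluoride and the free epoxy phenol is cyclised without isolation, so that no phenoxide meets the oxirane.

Step 1
Reactants: 1 (2S,5S)-hexane-2,5-diol
Product: 2 (2S,5S)-hexane-2,5-diyl dimethanesulfonate
Conditions: MsCl, Et3N, CH2Cl2, 0 °C
Reagents that add atoms: methanesulfonyl chloride, CS(=O)(=O)Cl
Why: Sulfonylation at oxygen (mesylate formation) breaks no C–O bond, so both carbinol centres keep the S configuration and become leaving groups.

Step 2
Reactants: 2 (2S,5S)-hexane-2,5-diyl dimethanesulfonate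
Product: 3 (2R,5R)-2,5-dimethylthiolane
Conditions: Na2S·9H2O, DMSO, rt; distillation
Reagents that add atoms: sodium sulfide (Na2S), [Na+].[Na+].[S-2]
Why: Double SN2 thioetherification (intermolecular displacement, then 5-exo-tet closure by the thiolate) inverts both carbons, so the (S,S)-dimesylate should give the trans (R,R)-thiolane, an established way to this C2-symmetric sulfide.

Step 3
Reactants: 4 3,4-bis(benzyloxy)benzyl alcohol
Product: 5 3,4-bis(benzyloxy)benzyl bromide
Conditions: PBr3, Et2O, 0 °C
Reagents that add atoms: phosphorus tribromide, BrP(Br)Br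
Why: Bromination of a primary benzylic alcohol through its phosphite ester is routine and leaves the aryl benzyl ethers alone; the bromide is used at once because the ring B donor groups make it labile.

Step 4
Reactants: 5 3,4-bis(benzyloxy)benzyl bromide; 3 (2R,5R)-2,5-dimethylthiolane
Product: 6 (2R,5R)-1-[3,4-bis(benzyloxy)benzyl]-2,5-dimethylthiolanium tetrafluoroborate
Conditions: NaBF4, CH2Cl2/H2O, rt
Reagents that add atoms: sodium tetrafluoroborate, [Na+].F[B-](F)(F)F
Why: S-Alkylation of the sulfide by the reactive benzylic bromide with anion exchange in the flask should give one salt, since the two lone pairs of the C2-symmetric sulfide are homotopic and sulfur is therefore no stereocentre, and tetrafluoroborate cannot dealkylate the cation as bromide would.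

Step 5
Reactants: 7 2,4,6-trihydroxybenzaldehyde
Product: 8 2,4,6-tris(tert-butyldimethylsilyloxy)benzaldehyde
Conditions: TBSCl (excess), imidazole, DMF, rt
Reagents that add atoms: tert-butyldimethylsilyl chloride, CC(C)(C)[Si](C)(C)Cl
Why: Silyl ether formation with excess silyl chloride and imidazole masks all three phenols, the hydrogen-bonded ortho ones included, as ethers that tolerate amide bases and cold dilute acid but leave with fluoride.

Step 6
Reactants: 8 2,4,6-tris(tert-butyldimethylsilyloxy)benzaldehyde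
Product: 9 2-(2-methoxyethenyl)-1,3,5-tris(tert-butyldimethylsilyloxy)benzene (E/Z mixture)
Conditions: MeOCH2PPh3Cl, KN(SiMe3)2, THF, 0 °C → rt
Reagents that add atoms: (methoxymethyl)triphenylphosphonium chloride, COC[P+](c1ccccc1)(c1ccccc1)c1ccccc1.[Cl-]
Why: Wittig methoxymethylenation of the non-enolisable aryl aldehyde adds the carbon that becomes C3; the silylamide base forms the ylide without an alkoxide that would attack the aryl silyl ethers, and the alkene geometry is irrelevant because both isomers hydrolyse to the same aldehyde.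

Step 7
Reactants: 9 2-(2-methoxyethenyl)-1,3,5-tris(tert-butyldimethylsilyloxy)benzene
Product: 10 2-[2,4,6-tris(tert-butyldimethylsilyloxy)phenyl]acetaldehyde
Conditions: 1 M aq. HCl, THF, 0 °C → rt; used crude
Reagents that add atoms: water, O
Why: Acid-catalysed enol ether hydrolysis (protonation at the carbon next to ring A, addition of water to the oxocarbenium ion, loss of methanol) should unmask the arylacetaldehyde while aryl tert-butyldimethylsilyl ethers tolerate cold dilute acid, and the aldehyde is taken on directly to avoid self-condensation.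

Step 8
Reactants: 6 (2R,5R)-1-[3,4-bis(benzyloxy)benzyl]-2,5-dimethylthiolanium tetrafluoroborate; 10 2-[2,4,6-tris(tert-butyldimethylsilyloxy)phenyl]acetaldehyde
Product: 13 (2S,3S)-2-[3,4-bis(benzyloxy)phenyl]-3-[2,4,6-tris(tert-butyldimethylsilyloxy)benzyl]oxirane, via sulfonium benzylide 11 (not isolated), via anti betaine 12 (not isolated)
Conditions: 6 (1.3 equiv), KN(SiMe3)2 (1.2 equiv), THF, −78 °C; then 10 added slowly, −78 → −40 °C; pH 7 quench, Et3N-deactivated silica
Reagents that add atoms: none
Why: Deprotonation of 6 at the benzylic carbon gives ylide 11, whose carbanion (the future C2) adds to the carbonyl carbon of 10 (the future C3) to give the anti betaine 12, and the alkoxide then displaces the thiolane by backside attack. The closest known reaction type is the asymmetric Johnson–Corey–Chaykovsky epoxidation of aldehydes, aliphatic ones included, with benzylides of chiral C2-symmetric thiolanes. The oxirane closes in a 3-exo-tet mode with inversion at the ylide carbon. The C2 stereocentre is set by the thiolane, since the aryl group of the ylide points away from the ring and the methyl group cis to the benzylidene blocks one face, so the aldehyde should be met on the face that leads to S; the C3 stereocentre is set relative to C2 by the preference for the anti betaine, the syn betaine closing slowly and reverting. The step needs carbonyl addition to win over proton transfer from the α-CH2 of 10, which the preformed ylide at −78 °C, the absence of excess base and the two ortho silyloxy groups that twist ring A out of conjugation with an enolate should favour, and it needs trans and facial selectivity, which the semi-stabilised benzylide and the C2-symmetric sulfide supply.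

Step 9
Reactants: 13 (2S,3S)-2-[3,4-bis(benzyloxy)phenyl]-3-[2,4,6-tris(tert-butyldimethylsilyloxy)benzyl]oxirane
Product: 15 (2R,3S)-2-[3,4-bis(benzyloxy)phenyl]chromane-3,5,7-triol, via epoxy triol 14 (not isolated)
Conditions: Bu4NF/AcOH (1:1), THF, 0 °C; aqueous wash; then PPTS (cat.), CH2Cl2, 0 °C → rt
Reagents that add atoms: none
Why: Acetic-acid-buffered fluoride cleaves the three aryl silyl ethers to neutral phenols, so that no phenoxide opens the oxirane at C3 in a 5-exo mode, and mild Brønsted acid then triggers a 6-endo epoxide-opening cycloetherification in which an ortho hydroxyl of ring A (the two are equivalent) attacks C2, activated by the 4-benzyloxy group of ring B, from the side opposite the oxirane oxygen, which inverts C2 from S to R, leaves C3 unchanged as the 3-hydroxyl and should give the 2,3-trans chroman with O5 and O7 free.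

Step 10
Reactants: 16 3,4,5-tris(benzyloxy)benzoic acid
Product: 17 3,4,5-tris(benzyloxy)benzoyl chloride
Conditions: (COCl)2, DMF (cat.), CH2Cl2, 0 °C → rt
Reagents that add atoms: oxalyl chloride, O=C(Cl)C(=O)Cl
Why: Acid chloride formation with oxalyl chloride under Vilsmeier-type catalysis by DMF is standard for this benzyl-protected gallic acid and gives only volatile by-products.

Step 11
Reactants: 15 (2R,3S)-2-[3,4-bis(benzyloxy)phenyl]chromane-3,5,7-triol; 17 3,4,5-tris(benzyloxy)benzoyl chloride
Product: 18 (2R,3S)-2-[3,4-bis(benzyloxy)phenyl]-3-hydroxychromane-5,7-diyl bis[3,4,5-tris(benzyloxy)benzoate]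
Conditions: 17 (2.2 equiv), Et3N, CH2Cl2, −20 → 0 °C, no DMAP
Reagents that add atoms: none
Why: Base-mediated esterification with an acid chloride should be selective for the two phenols, because their triethylammonium phenoxides react far faster with the hindered aroyl chloride than the secondary C3 alcohol does when no acyl-transfer catalyst is present, and no stereocentre is involved.

Step 12
Reactants: 18 (2R,3S)-2-[3,4-bis(benzyloxy)phenyl]-3-hydroxychromane-5,7-diyl bis[3,4,5-tris(benzyloxy)benzoate]
Product: 19 (2R,3S)-2-(3,4-dihydroxyphenyl)-3-hydroxychromane-5,7-diyl bis(3,4,5-trihydroxybenzoate) (catechin 5,7-di-O-gallate)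
Conditions: H2 (1 atm), Pd(OH)2 on carbon, THF/EtOAc, rt
Reagents that add atoms: none
Why: Catalytic hydrogenolysis should cleave all eight benzyl ethers to toluene while the aryl gallate esters and the chroman C2–O1 bond survive at ambient pressure, the aprotic solvent prevents transesterification, and neither stereocentre is touched.

Compound list
1 | (2S,5S)-hexane-2,5-diol | C[C@H](O)CC[C@H](C)O | starting material
2 | (2S,5S)-hexane-2,5-diyl dimethanesulfonate | C[C@H](OS(C)(=O)=O)CC[C@H](C)OS(C)(=O)=O | intermediate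
3 | (2R,5R)-2,5-dimethylthiolane | C[C@@H]1CC[C@@H](C)S1 | intermediate
4 | 3,4-bis(benzyloxy)benzyl alcohol | OCc1ccc(OCc2ccccc2)c(OCc2ccccc2)c1 | starting material
5 | 3,4-bis(benzyloxy)benzyl bromide | BrCc1ccc(OCc2ccccc2)c(OCc2ccccc2)c1 | intermediate
6 | (2R,5R)-1-[3,4-bis(benzyloxy)benzyl]-2,5-dimethylthiolanium tetrafluoroborate | C[C@@H]1CC[C@@H](C)[S+]1Cc1ccc(OCc2ccccc2)c(OCc2ccccc2)c1.F[B-](F)(F)F | intermediate
7 | 2,4,6-trihydroxybenzaldehyde | O=Cc1c(O)cc(O)cc1O | starting material
8 | 2,4,6-tris(tert-butyldimethylsilyloxy)benzaldehyde | O=Cc1c(O[Si](C)(C)C(C)(C)C)cc(O[Si](C)(C)C(C)(C)C)cc1O[Si](C)(C)C(C)(C)C | intermediate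
9 | 2-(2-methoxyethenyl)-1,3,5-tris(tert-butyldimethylsilyloxy)benzene, E/Z mixture | COC=Cc1c(O[Si](C)(C)C(C)(C)C)cc(O[Si](C)(C)C(C)(C)C)cc1O[Si](C)(C)C(C)(C)C | intermediate
10 | 2-[2,4,6-tris(tert-butyldimethylsilyloxy)phenyl]acetaldehyde | O=CCc1c(O[Si](C)(C)C(C)(C)C)cc(O[Si](C)(C)C(C)(C)C)cc1O[Si](C)(C)C(C)(C)C | intermediate
11 | (2R,5R)-2,5-dimethylthiolanium 3,4-bis(benzyloxy)benzylide | C[C@@H]1CC[C@@H](C)[S+]1[CH-]c1ccc(OCc2ccccc2)c(OCc2ccccc2)c1 | intermediate (not isolated)
12 | anti betaine, (1R,2S)-1-[3,4-bis(benzyloxy)phenyl]-1-[(2R,5R)-2,5-dimethylthiolan-1-ium-1-yl]-3-[2,4,6-tris(tert-butyldimethylsilyloxy)phenyl]propan-2-olate | C[C@@H]1CC[C@@H](C)[S+]1[C@H](c1ccc(OCc2ccccc2)c(OCc2ccccc2)c1)[C@@H]([O-])Cc1c(O[Si](C)(C)C(C)(C)C)cc(O[Si](C)(C)C(C)(C)C)cc1O[Si](C)(C)C(C)(C)C | intermediate (not isolated)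
13 | (2S,3S)-2-[3,4-bis(benzyloxy)phenyl]-3-[2,4,6-tris(tert-butyldimethylsilyloxy)benzyl]oxirane | c1ccccc1COc1ccc([C@@H]2O[C@H]2Cc2c(O[Si](C)(C)C(C)(C)C)cc(O[Si](C)(C)C(C)(C)C)cc2O[Si](C)(C)C(C)(C)C)cc1OCc1ccccc1 | intermediate
14 | 2-{[(2S,3S)-3-[3,4-bis(benzyloxy)phenyl]oxiran-2-yl]methyl}benzene-1,3,5-triol | c1ccccc1COc1ccc([C@@H]2O[C@H]2Cc2c(O)cc(O)cc2O)cc1OCc1ccccc1 | intermediate (not isolated)
15 | (2R,3S)-2-[3,4-bis(benzyloxy)phenyl]chromane-3,5,7-triol | Oc1cc(O)c2c(c1)O[C@H](c1ccc(OCc3ccccc3)c(OCc3ccccc3)c1)[C@@H](O)C2 | intermediate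
16 | 3,4,5-tris(benzyloxy)benzoic acid | OC(=O)c1cc(OCc2ccccc2)c(OCc2ccccc2)c(OCc2ccccc2)c1 | starting material
17 | 3,4,5-tris(benzyloxy)benzoyl chloride | ClC(=O)c1cc(OCc2ccccc2)c(OCc2ccccc2)c(OCc2ccccc2)c1 | intermediate
18 | (2R,3S)-2-[3,4-bis(benzyloxy)phenyl]-3-hydroxychromane-5,7-diyl bis[3,4,5-tris(benzyloxy)benzoate] | O=C(Oc1cc(OC(=O)c2cc(OCc3ccccc3)c(OCc3ccccc3)c(OCc3ccccc3)c2)c2c(c1)O[C@H](c1ccc(OCc3ccccc3)c(OCc3ccccc3)c1)[C@@H](O)C2)c1cc(OCc2ccccc2)c(OCc2ccccc2)c(OCc2ccccc2)c1 | intermediate
19 | (2R,3S)-2-(3,4-dihydroxyphenyl)-3-hydroxychromane-5,7-diyl bis(3,4,5-trihydroxybenzoate), catechin 5,7-di-O-gallate | O=C(Oc1cc(OC(=O)c2cc(O)c(O)c(O)c2)c2c(c1)O[C@H](c1ccc(O)c(O)c1)[C@@H](O)C2)c1cc(O)c(O)c(O)c1 | target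

Total step count: 12. Longest linear sequence: 7 steps (steps 1, 2, 4, 8, 9, 11, 12; the ring A branch, steps 5, 6, 7, 8, 9, 11, 12, is equally long).

Steps most likely to fail

1. Step 8. The ylide may take a proton from the α-methylene of 10 (enolisation, then aldol condensation) and fail to add to the carbonyl group. Leakage through the syn betaine or the other ylide face would erode trans and enantiomeric purity.
Fallback, setting out from 10 and coming back at 13: the ring B carbon is attached by cross-coupling, and the oxirane is made by reagent-controlled epoxidation. Takai iodo-olefination of 10 (CrCl2, CHI3, THF, 0 °C), which involves no basic carbanion, should give 2-[(2E)-3-iodoprop-2-en-1-yl]-1,3,5-tris(tert-butyldimethylsilyloxy)benzene F1. Suzuki–Miyaura coupling of this iodide with commercial 3,4-bis(benzyloxy)phenylboronic acid (Pd(PPh3)4, K3PO4, THF/H2O, 40 °C) should give (E)-1-[3,4-bis(benzyloxy)phenyl]-3-[2,4,6-tris(tert-butyldimethylsilyloxy)phenyl]prop-1-ene F2 with retention of the alkene geometry. Shi epoxidation of this alkene with the L-fructose-derived enantiomer of the ketone catalyst (KHSO5 as 2KHSO5·KHSO4·K2SO4, K2CO3 buffer, MeCN/dimethoxymethane/H2O, 0 °C), a method that is reliable for trans-β-alkylstyrenes, should then give the (2S,3S)-oxirane 13.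

2. Step 9. A phenoxide formed during desilylation may attack C3 in a 5-exo mode, or ionisation at C2 may be followed by a hydride shift to the ketone before ring closure.
Fallback, setting out from 13 and coming back at 15: the oxirane is removed before the phenols are freed, and the ring is closed by cyclodehydration. Acid-catalysed hydration of 13 (HClO4 cat., THF/H2O, 0 °C) should open the oxirane at the benzylic carbon to (2S)-1-[3,4-bis(benzyloxy)phenyl]-3-[2,4,6-tris(tert-butyldimethylsilyloxy)phenyl]propane-1,2-diol F3, of which both C1 epimers are usable. Bu4NF/AcOH in THF should then give 2-{(2S)-3-[3,4-bis(benzyloxy)phenyl]-2,3-dihydroxypropyl}benzene-1,3,5-triol F4, which has no oxirane left for a phenoxide to attack. Acid-catalysed cyclodehydration of this pentol (TsOH cat., THF/CH2Cl2), a known closure of 1,3-diarylpropane-1,2-diols to flavan-3-ols, runs through the 4-benzyloxybenzyl cation at the benzylic carbon. It should favour the 2,3-trans chroman 15, with the cis isomer removed by chromatography; C3 is never touched, so the enantiomeric purity is kept.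

3. Step 11. Acylation of the C3 hydroxyl may compete with the second phenol (over-galloylation), or the more hindered O5 may react incompletely.
Fallback, setting out from 15 and coming back at 18: the C3 hydroxyl is masked first. Exhaustive silylation of 15 (TBSCl, imidazole, DMF) should give (2R,3S)-2-[3,4-bis(benzyloxy)phenyl]-3,5,7-tris(tert-butyldimethylsilyloxy)chromane F5. Selective cleavage of the two aryl silyl ethers (Cs2CO3, DMF/H2O, rt) should give (2R,3S)-2-[3,4-bis(benzyloxy)phenyl]-3-(tert-butyldimethylsilyloxy)chromane-5,7-diol F6. Acylation with 17 (Et3N, DMAP, CH2Cl2) should give (2R,3S)-2-[3,4-bis(benzyloxy)phenyl]-3-(tert-butyldimethylsilyloxy)chromane-5,7-diyl bis[3,4,5-tris(benzyloxy)benzoate] F7. HF·pyridine (THF, 0 °C), which leaves aryl esters alone, should then remove the alkyl silyl ether and give 18.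

Further compounds
F1 | step 8 | 2-[(2E)-3-iodoprop-2-en-1-yl]-1,3,5-tris(tert-butyldimethylsilyloxy)benzene | I/C=C/Cc1c(O[Si](C)(C)C(C)(C)C)cc(O[Si](C)(C)C(C)(C)C)cc1O[Si](C)(C)C(C)(C)C
F2 | step 8 | (E)-1-[3,4-bis(benzyloxy)phenyl]-3-[2,4,6-tris(tert-butyldimethylsilyloxy)phenyl]prop-1-ene | c1ccccc1COc1ccc(/C=C/Cc2c(O[Si](C)(C)C(C)(C)C)cc(O[Si](C)(C)C(C)(C)C)cc2O[Si](C)(C)C(C)(C)C)cc1OCc1ccccc1
F3 | step 9 | (2S)-1-[3,4-bis(benzyloxy)phenyl]-3-[2,4,6-tris(tert-butyldimethylsilyloxy)phenyl]propane-1,2-diol, C1 epimers | OC(c1ccc(OCc2ccccc2)c(OCc2ccccc2)c1)[C@@H](O)Cc1c(O[Si](C)(C)C(C)(C)C)cc(O[Si](C)(C)C(C)(C)C)cc1O[Si](C)(C)C(C)(C)C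
F4 | step 9 | 2-{(2S)-3-[3,4-bis(benzyloxy)phenyl]-2,3-dihydroxypropyl}benzene-1,3,5-triol, C3 epimers | OC(c1ccc(OCc2ccccc2)c(OCc2ccccc2)c1)[C@@H](O)Cc1c(O)cc(O)cc1O
F5 | step 11 | (2R,3S)-2-[3,4-bis(benzyloxy)phenyl]-3,5,7-tris(tert-butyldimethylsilyloxy)chromane | CC(C)(C)[Si](C)(C)Oc1cc(O[Si](C)(C)C(C)(C)C)c2c(c1)O[C@H](c1ccc(OCc3ccccc3)c(OCc3ccccc3)c1)[C@@H](O[Si](C)(C)C(C)(C)C)C2
F6 | step 11 | (2R,3S)-2-[3,4-bis(benzyloxy)phenyl]-3-(tert-butyldimethylsilyloxy)chromane-5,7-diol | Oc1cc(O)c2c(c1)O[C@H](c1ccc(OCc3ccccc3)c(OCc3ccccc3)c1)[C@@H](O[Si](C)(C)C(C)(C)C)C2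
F7 | step 11 | (2R,3S)-2-[3,4-bis(benzyloxy)phenyl]-3-(tert-butyldimethylsilyloxy)chromane-5,7-diyl bis[3,4,5-tris(benzyloxy)benzoate] | O=C(Oc1cc(OC(=O)c2cc(OCc3ccccc3)c(OCc3ccccc3)c(OCc3ccccc3)c2)c2c(c1)O[C@H](c1ccc(OCc3ccccc3)c(OCc3ccccc3)c1)[C@@H](O[Si](C)(C)C(C)(C)C)C2)c1cc(OCc2ccccc2)c(OCc2ccccc2)c(OCc2ccccc2)c1
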